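## Retrosynthetic overview

1. The target comes from a bis-O-allyl C4′-formate by one zerovalent-palladium/morpholine unmasking. The trans-epoxy alcohol comes from Mitsunobu inversion of the cis-epoxy alcohol, itself from Luche reduction of an epoxy ketone made by hydroxyl-directed nucleophilic epoxidation.
2. Key step: the 4-hydroxy-4-pyridonyl-cyclohexenone is made from an achiral p-quinol (4-hydroxycyclohexa-2,5-dienone) by a ligand-controlled copper hydride desymmetrizing 1,4-reduction on the fully assembled decalin–pyridone. This one catalytic step sets C1′, which then relays C2′, C3′ and C4′, so no enantiopure epoxy ketone building block is needed.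
3. The 3-acyl group and the p-quinol are attached to 3,5-dibromo-1,4-bis(allyloxy)pyridin-2-one by two successive halogen–metal exchanges (C3 with the decalin aldehyde, C5 with p-benzoquinone monoketal). The N–O bond is bought in as a pyridine N-oxide.
4. The decalin aldehyde comes from a substrate-controlled Me2AlCl intramolecular Diels–Alder reaction of a trienal made from (R)-citronellal.
5. Ring order: pyridone ring (commercial N-oxide), then decalin rings A and B together (Diels–Alder), then the six-membered carbocycle brought in intact as the quinone monoketal, then the oxirane last.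

Assumption: the sense of induction of the chiral copper hydride on this p-quinol is not known in advance. (R)-DTBM-SEGPHOS is written; its enantiomer is used if the C1′ epimer forms (the two products are diastereomers, so this is read directly by NMR).

Assumption: compounds 1, 2, 7, 10 and 17 are taken as catalogue compounds.

Numbering used in the text: cyclohexane carbons are C1′ (carbinol carbon bound to the pyridone), C2′/C3′ (epoxide carbons, C2′ next to C1′), C4′ (secondary carbinol), C5′ and C6′.

## Route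

Step 1
Reactants: 1 (R)-citronellal; 2 diethyl [(2E)-but-2-en-1-yl]phosphonate
Product: 4 (2E,4E,7R)-7,11-dimethyldodeca-2,4,10-triene, via lithiated phosphonate 3 (not isolated)
Conditions: 2, n-BuLi, THF, −78 °C; then 1, DMPU, −78 °C → rt
Reagents that add atoms: none
Why: Horner–Wadsworth–Emmons olefination of the aldehyde with the α-lithiated allylic phosphonate builds the (E,E)-diene (new C=C formed E, crotyl C=C keeps its geometry) and does not touch the citronellal stereocentre, which becomes C6 of the decalin.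

Step 2
Reactants: 4
Product: 6 (4R,6E,8E)-4-methyldeca-6,8-dienal, via epoxide 5 (not isolated)
Conditions: mCPBA (1.0 equiv), CH2Cl2, −20 °C; then H5IO6, THF/H2O, 0 °C
Reagents that add atoms: mCPBA, O=C(OO)c1cccc(Cl)c1; water, O
Why: the trisubstituted alkene is the most nucleophilic π-bond and is epoxidised (Prilezhaev reaction) ahead of the conjugated diene, and periodic acid then opens and cleaves the epoxide (glycol cleavage) to the aldehyde and acetone without affecting the stereocentre.

Step 3
Reactants: 6; 7 (triphenylphosphoranylidene)acetaldehyde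
Product: 8 (2E,6R,8E,10E)-6-methyldodeca-2,8,10-trienal
Conditions: toluene, 70 °C
Reagents that add atoms: none
Why: Wittig reaction with the stabilised formyl ylide gives the (E)-enal and stops after one homologation because the product enal is less electrophilic than the saturated aldehyde.

Step 4
Reactants: 8
Product: 9 (1R,2R,4aS,6R,8aR)-2,6-dimethyl-1,2,4a,5,6,7,8,8a-octahydronaphthalene-1-carbaldehyde
Conditions: Me2AlCl (1.1 equiv), CH2Cl2, −78 → −30 °C; 1 M aq. HCl quench
Reagents that add atoms: none
Why: Lewis acid-promoted intramolecular Diels–Alder reaction through the endo transition state, with the four-carbon tether in a chair that keeps the C6 methyl equatorial, sets C1, C2, C4a and C8a in one step as the trans-fused decalin with equatorial 1-formyl and cis 2-methyl.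

Step 5
Reactants: 10 2-chloro-4-nitropyridine 1-oxide
Product: 11 2-chloro-4-(prop-2-en-1-yloxy)pyridine 1-oxide
Conditions: allyl alcohol, NaH, THF, 0 °C → rt
Reagents that add atoms: allyl alcohol, C=CCO
Why: nucleophilic aromatic substitution in which alkoxide displaces the 4-nitro group of the N-oxide faster than the 2-chloride installs the 4-oxygen as its allyl ether on a ring that already carries the N–O bond of the target.

Step 6
Reactants: 11
Product: 13 1,4-bis(prop-2-en-1-yloxy)pyridin-2(1H)-one, via sodium pyridinolate 12 (not isolated)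
Conditions: NaOH (2.2 equiv), H2O, 90 °C; then allyl bromide, MeOH, 50 °C
Reagents that add atoms: sodium hydroxide, [Na+].[OH-]; allyl bromide, C=CCBr
Why: hydroxide displaces the 2-chloride α to the N-oxide (nucleophilic aromatic substitution) to give the 1-hydroxy-2-pyridone as its sodium salt, whose N–O oxygen is then alkylated by allyl bromide (Williamson-type O-alkylation).

Step 7
Reactants: 13
Product: 14 3,5-dibromo-1,4-bis(prop-2-en-1-yloxy)pyridin-2(1H)-one
Conditions: NBS (2.1 equiv), MeCN, 0 °C → rt
Reagents that add atoms: N-bromosuccinimide, O=C1CCC(=O)N1Br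
Why: electrophilic aromatic bromination at C3 and C5, both ortho to the 4-allyloxy group and activated as enamide positions, is much faster than attack on the allyl alkenes.

Step 8
Reactants: 14; 9
Product: 16 C3 bromo carbinol (both carbinol epimers), via arylmagnesium chloride 15 (not isolated)
Conditions: i-PrMgCl·LiCl (1.05 equiv), THF, −40 °C; then 9, −40 → 0 °C; aq. NH4Cl
Reagents that add atoms: none
Why: bromine–magnesium exchange occurs at C3, where the carbanion is flanked by the chelating C2 carbonyl and the C4 alkoxy group, and the Grignard reagent adds 1,2 to the aldehyde without touching the allyl ethers; the new carbinol centre is uncontrolled and is erased in step 10.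

Step 9
Reactants: 16; 17 4,4-dimethoxycyclohexa-2,5-dien-1-one
Product: 20 p-quinol carbinol, via dilithio species 18 (not isolated), via dimethyl ketal adduct 19 (not isolated)
Conditions: n-BuLi (2.1 equiv), THF, −78 °C; then 17, −78 → −40 °C; then AcOH, H2O, THF, rt
Reagents that add atoms: water, O
Why: one equivalent of n-BuLi forms the lithium alkoxide and the second effects bromine–lithium exchange at C5, the aryllithium adds 1,2 to the quinone monoketal carbonyl, and dilute acid hydrolyses the dimethyl ketal to the achiral 4-aryl-4-hydroxycyclohexadienone, so no ring stereocentre is created yet.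

Step 10
Reactants: 20
Product: 21 p-quinol ketone
Conditions: Dess–Martin periodinane, CH2Cl2, 0 °C → rt
Reagents that add atoms: none
Why: Dess–Martin oxidation converts both carbinol epimers into the single 3-acyl ketone and cannot oxidise the tertiary p-quinol hydroxyl.

Step 11
Reactants: 21
Product: 23 (1′S)-4′-hydroxy-enone, via bis-silyl dienol ether 22 (not isolated)
Conditions: Cu(OAc)2 (5 mol %), (R)-DTBM-SEGPHOS (5.5 mol %), (EtO)2MeSiH (2.2 equiv), toluene, −40 → −20 °C; then 0.5 M aq. HCl, THF, 0 °C
Reagents that add atoms: none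
Why: Proposed new method: the ligand-bound copper hydride adds hydride to the β-carbon of one of the two enantiotopic enone halves of the free p-quinol and the resulting silyl dienol ether is inert to a second reduction, so the catalyst alone fixes C1′ (a minor C1′ epimer is a separable diastereomer) while the twisted, doubly ortho-substituted 3-acyl ketone is left alone; the closest known reaction type is copper hydride-catalysed enantioselective conjugate reduction used to desymmetrize 4,4-disubstituted cyclohexadienones.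

Step 12
Reactants: 23
Product: 24 epoxy ketone
Conditions: t-BuOOH, BnMe3NOH (10 mol %), THF, 0 °C
Reagents that add atoms: tert-butyl hydroperoxide, CC(C)(C)OO
Why: Weitz–Scheffer nucleophilic epoxidation, in which t-BuOO− attacks the enone β-carbon C2′ from the face of the small hydrogen-bonding hydroxyl and away from the bulky pyridone, gives the epoxide cis to the tertiary OH and ignores the electron-neutral decalin and allyl alkenes.

Step 13
Reactants: 24
Product: 25 cis-epoxy alcohol (C4′ epimer of the target pattern)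
Conditions: NaBH4, CeCl3·7H2O, MeOH/THF, −78 °C
Reagents that add atoms: none
Why: Luche reduction, in which hydride attacks the α,β-epoxy ketone anti to the epoxide C–O bond (Felkin–Anh/Cornforth control), gives the C4′ alcohol cis to the epoxide while the hindered 3-acyl ketone does not react at −78 °C.

Step 14
Reactants: 25
Product: 26 trans-epoxy formate
Conditions: PPh3, diisopropyl azodicarboxylate, HCO2H, THF, 0 °C → rt
Reagents that add atoms: formic acid, O=CO
Why: Mitsunobu reaction with formic acid displaces the oxyphosphonium by SN2 from the face opposite the epoxide, which inverts C4′ to the configuration trans to the epoxide and to the tertiary OH, the latter being too hindered to be activated.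

Step 15
Reactants: 26
Product: 27 target
Conditions: Pd(PPh3)4 (5 mol %), morpholine (10 equiv), THF/MeOH, rt; work-up at pH 4
Reagents that add atoms: none
Why: zerovalent palladium ionises both O-allyl groups (Tsuji–Trost deallylation) and morpholine traps the π-allyl fragments and aminolyses the formate, which frees the N-hydroxy, 4-hydroxy and C4′ hydroxy groups under near-neutral conditions that spare the epoxide, the tertiary alcohol and the decalin alkene.

## Compound list

Dec = (1R,2R,4aS,6R,8aR)-2,6-dimethyl-1,2,4a,5,6,7,8,8a-octahydronaphthalen-1-yl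

1 | (3R)-3,7-dimethyloct-6-enal, (R)-citronellal | O=CC[C@H](C)CCC=C(C)C | starting material
2 | diethyl [(2E)-but-2-en-1-yl]phosphonate | CCOP(=O)(C/C=C/C)OCC | starting material
3 | lithium (2E)-1-(diethoxyphosphoryl)but-2-en-1-ide | [Li+].CCOP(=O)([CH-]/C=C/C)OCC | intermediate
4 | (2E,4E,7R)-7,11-dimethyldodeca-2,4,10-triene | C/C=C/C=C/C[C@H](C)CCC=C(C)C | intermediate
5 | 2,2-dimethyl-3-[(3R,5E,7E)-3-methylnona-5,7-dien-1-yl]oxirane (both epoxide epimers) | C/C=C/C=C/C[C@H](C)CCC1OC1(C)C | intermediate
6 | (4R,6E,8E)-4-methyldeca-6,8-dienal | C/C=C/C=C/C[C@H](C)CCC=O | intermediate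
7 | (triphenylphosphoranylidene)acetaldehyde | O=CC=P(c1ccccc1)(c1ccccc1)c1ccccc1 | starting material
8 | (2E,6R,8E,10E)-6-methyldodeca-2,8,10-trienal | C/C=C/C=C/C[C@H](C)CC/C=C/C=O | intermediate
9 | (1R,2R,4aS,6R,8aR)-2,6-dimethyl-1,2,4a,5,6,7,8,8a-octahydronaphthalene-1-carbaldehyde | C[C@@H]1CC[C@H]2[C@H](C=O)[C@H](C)C=C[C@@H]2C1 | intermediate
10 | 2-chloro-4-nitropyridine 1-oxide | [O-][n+]1ccc(cc1Cl)[N+](=O)[O-] | starting material
11 | 2-chloro-4-(prop-2-en-1-yloxy)pyridine 1-oxide | [O-][n+]1ccc(OCC=C)cc1Cl | intermediate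
12 | sodium 2-oxo-4-(prop-2-en-1-yloxy)pyridin-1(2H)-olate | [Na+].[O-]n1ccc(OCC=C)cc1=O | intermediate
13 | 1,4-bis(prop-2-en-1-yloxy)pyridin-2(1H)-one | C=CCOn1ccc(OCC=C)cc1=O | intermediate
14 | 3,5-dibromo-1,4-bis(prop-2-en-1-yloxy)pyridin-2(1H)-one | C=CCOn1cc(Br)c(OCC=C)c(Br)c1=O | intermediate
15 | [5-bromo-2-oxo-1,4-bis(prop-2-en-1-yloxy)-1,2-dihydropyridin-3-yl]magnesium chloride | C=CCOn1cc(Br)c(OCC=C)c([Mg]Cl)c1=O | intermediate
16 | 5-bromo-3-[Dec(hydroxy)methyl]-1,4-bis(prop-2-en-1-yloxy)pyridin-2(1H)-one (both carbinol epimers) | C[C@@H]1CC[C@H]2[C@H](C(O)c3c(OCC=C)c(Br)cn(OCC=C)c3=O)[C@H](C)C=C[C@@H]2C1 | intermediate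
17 | 4,4-dimethoxycyclohexa-2,5-dien-1-one | COC1(OC)C=CC(=O)C=C1 | starting material
18 | lithium alkoxide of 16 lithiated at pyridone C5 in place of bromine | C[C@@H]1CC[C@H]2[C@H](C(O[Li])c3c(OCC=C)c([Li])cn(OCC=C)c3=O)[C@H](C)C=C[C@@H]2C1 | intermediate
19 | dilithium dialkoxide of 3-[Dec(hydroxy)methyl]-5-(1-hydroxy-4,4-dimethoxycyclohexa-2,5-dien-1-yl)-1,4-bis(prop-2-en-1-yloxy)pyridin-2(1H)-one | C[C@@H]1CC[C@H]2[C@H](C(O[Li])c3c(OCC=C)c(C4(O[Li])C=CC(OC)(OC)C=C4)cn(OCC=C)c3=O)[C@H](C)C=C[C@@H]2C1 | intermediate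
20 | 3-[Dec(hydroxy)methyl]-5-(1-hydroxy-4-oxocyclohexa-2,5-dien-1-yl)-1,4-bis(prop-2-en-1-yloxy)pyridin-2(1H)-one (both carbinol epimers) | C[C@@H]1CC[C@H]2[C@H](C(O)c3c(OCC=C)c(C4(O)C=CC(=O)C=C4)cn(OCC=C)c3=O)[C@H](C)C=C[C@@H]2C1 | intermediate
21 | 3-(Dec-carbonyl)-5-(1-hydroxy-4-oxocyclohexa-2,5-dien-1-yl)-1,4-bis(prop-2-en-1-yloxy)pyridin-2(1H)-one | C[C@@H]1CC[C@H]2[C@H](C(=O)c3c(OCC=C)c(C4(O)C=CC(=O)C=C4)cn(OCC=C)c3=O)[C@H](C)C=C[C@@H]2C1 | intermediate
22 | 3-(Dec-carbonyl)-5-[(1S)-1,4-bis{[diethoxy(methyl)silyl]oxy}cyclohexa-2,4-dien-1-yl]-1,4-bis(prop-2-en-1-yloxy)pyridin-2(1H)-one | C[C@@H]1CC[C@H]2[C@H](C(=O)c3c(OCC=C)c([C@]4(O[Si](C)(OCC)OCC)CC=C(O[Si](C)(OCC)OCC)C=C4)cn(OCC=C)c3=O)[C@H](C)C=C[C@@H]2C1 | intermediate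
23 | 3-(Dec-carbonyl)-5-[(1S)-1-hydroxy-4-oxocyclohex-2-en-1-yl]-1,4-bis(prop-2-en-1-yloxy)pyridin-2(1H)-one | C[C@@H]1CC[C@H]2[C@H](C(=O)c3c(OCC=C)c([C@]4(O)CCC(=O)C=C4)cn(OCC=C)c3=O)[C@H](C)C=C[C@@H]2C1 | intermediate
24 | 3-(Dec-carbonyl)-5-[(1R,2R,6S)-2-hydroxy-5-oxo-7-oxabicyclo[4.1.0]heptan-2-yl]-1,4-bis(prop-2-en-1-yloxy)pyridin-2(1H)-one | C[C@@H]1CC[C@H]2[C@H](C(=O)c3c(OCC=C)c([C@]4(O)CCC(=O)[C@H]5O[C@H]54)cn(OCC=C)c3=O)[C@H](C)C=C[C@@H]2C1 | intermediate
25 | 3-(Dec-carbonyl)-5-[(1R,2R,5R,6R)-2,5-dihydroxy-7-oxabicyclo[4.1.0]heptan-2-yl]-1,4-bis(prop-2-en-1-yloxy)pyridin-2(1H)-one | C[C@@H]1CC[C@H]2[C@H](C(=O)c3c(OCC=C)c([C@]4(O)CC[C@@H](O)[C@H]5O[C@H]54)cn(OCC=C)c3=O)[C@H](C)C=C[C@@H]2C1 | intermediate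
26 | 3-(Dec-carbonyl)-5-[(1R,2R,5S,6R)-5-(formyloxy)-2-hydroxy-7-oxabicyclo[4.1.0]heptan-2-yl]-1,4-bis(prop-2-en-1-yloxy)pyridin-2(1H)-one | C[C@@H]1CC[C@H]2[C@H](C(=O)c3c(OCC=C)c([C@]4(O)CC[C@H](OC=O)[C@H]5O[C@H]54)cn(OCC=C)c3=O)[C@H](C)C=C[C@@H]2C1 | intermediate
27 | 3-(Dec-carbonyl)-5-[(1R,2R,5S,6R)-2,5-dihydroxy-7-oxabicyclo[4.1.0]heptan-2-yl]-1,4-dihydroxypyridin-2(1H)-one | C[C@@H]1CC[C@H]2[C@H](C(=O)c3c(O)c([C@]4(O)CC[C@H](O)[C@H]5O[C@H]54)cn(O)c3=O)[C@H](C)C=C[C@@H]2C1 | target

## Step count and risk

Total: 15 steps. Longest linear sequence: 12 steps (steps 1–4, then 8–15, from (R)-citronellal). The pyridone branch is 3 + 8 = 11 steps.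

The three steps most likely to fail, each with a fallback:

1. The copper hydride desymmetrization (step 11) may give poor facial control on a free p-quinol, or may over-reduce. The fallback sets out from 21 and comes back at 23. Both enone double bonds are reduced with [(Ph3P)CuH]6 (catalytic) and excess (EtO)2MeSiH, then aqueous acid, to give the achiral saturated hydroxy ketone F3. Enantiotopic α-deprotonation with lithium bis[(1R)-1-phenylethyl]amide (or its enantiomer, chosen by the same NMR read-out) and LiCl with Me3SiCl as internal quench at −100 °C gives the bis(trimethylsilyl) enol ether F4. Dehydrogenation of the silyl enol ether with 2-iodoxybenzoic acid/4-methoxypyridine N-oxide in DMSO and a mild acidic work-up removes the silyl groups and returns enone 23. This replaces reductive desymmetrization of the dienone by deprotonative desymmetrization of the ketone.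

2. The dianion bromine–lithium exchange and quinone monoketal addition (step 9) may suffer from attack of n-BuLi on the N-alkoxypyridone or from poor solubility of the dianion. The fallback sets out from 16 and comes back at 20. The carbinol is silylated (Et3SiCl, imidazole, DMF) to the triethylsilyl ether F1. F1 is exchanged with t-BuLi (2 equiv) at −95 °C, transmetalated with LaCl3·2LiCl, and the less basic organolanthanum reagent is added to 17 to give the silyl-protected dimethyl ketal adduct F2. Aqueous acetic acid then removes the ketal and the silyl ether together to give 20.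

3. The Mitsunobu inversion next to the epoxide (step 14) may give elimination or a low yield, and step 13 may be less cis-selective than expected. The fallback sets out from 24, skips 25 and 26, and comes back at 27. The epoxy ketone is reduced with Me4NBH(OAc)3 in MeCN/AcOH at −30 °C. The tertiary C1′ hydroxyl, which is cis to the epoxide, binds boron and delivers hydride across the ring through a boat conformer to the same face, so the C4′ hydroxyl forms trans to the epoxide directly and gives the trans-epoxy alcohol F5. F5 is deallylated under the conditions of step 15 to give 27.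

## Further compounds

F1 | step 9 | 5-bromo-3-{Dec[(triethylsilyl)oxy]methyl}-1,4-bis(prop-2-en-1-yloxy)pyridin-2(1H)-one (both epimers) | C[C@@H]1CC[C@H]2[C@H](C(O[Si](CC)(CC)CC)c3c(OCC=C)c(Br)cn(OCC=C)c3=O)[C@H](C)C=C[C@@H]2C1
F2 | step 9 | 3-{Dec[(triethylsilyl)oxy]methyl}-5-(1-hydroxy-4,4-dimethoxycyclohexa-2,5-dien-1-yl)-1,4-bis(prop-2-en-1-yloxy)pyridin-2(1H)-one (both epimers) | C[C@@H]1CC[C@H]2[C@H](C(O[Si](CC)(CC)CC)c3c(OCC=C)c(C4(O)C=CC(OC)(OC)C=C4)cn(OCC=C)c3=O)[C@H](C)C=C[C@@H]2C1
F3 | step 11 | 3-(Dec-carbonyl)-5-(1-hydroxy-4-oxocyclohexyl)-1,4-bis(prop-2-en-1-yloxy)pyridin-2(1H)-one | C[C@@H]1CC[C@H]2[C@H](C(=O)c3c(OCC=C)c(C4(O)CCC(=O)CC4)cn(OCC=C)c3=O)[C@H](C)C=C[C@@H]2C1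
F4 | step 11 | 3-(Dec-carbonyl)-5-[(1S)-1,4-bis(trimethylsilyloxy)cyclohex-3-en-1-yl]-1,4-bis(prop-2-en-1-yloxy)pyridin-2(1H)-one | C[C@@H]1CC[C@H]2[C@H](C(=O)c3c(OCC=C)c([C@]4(O[Si](C)(C)C)CCC(O[Si](C)(C)C)=CC4)cn(OCC=C)c3=O)[C@H](C)C=C[C@@H]2C1
F5 | step 14 | 3-(Dec-carbonyl)-5-[(1R,2R,5S,6R)-2,5-dihydroxy-7-oxabicyclo[4.1.0]heptan-2-yl]-1,4-bis(prop-2-en-1-yloxy)pyridin-2(1H)-one | C[C@@H]1CC[C@H]2[C@H](C(=O)c3c(OCC=C)c([C@]4(O)CC[C@H](O)[C@H]5O[C@H]54)cn(OCC=C)c3=O)[C@H](C)C=C[C@@H]2C1
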